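The cyclohexene ring (C1 and C4 benzoate carbons, C2=C3, C5 carbinol, C6 quaternary carbinol) is disconnected at C3–C4 and C5–C6. Carbons C6, C1, C2 and C3 with the C6 oxygen and hydroxymethyl group are the ring of a furfuryl ether; C4–C5 with both oxygens is vinylene carbonate. One Diels–Alder reaction closes the carbocycle as a 7-oxanorbornene, making the quaternary C6–O centre and the cis C5–O/C6–O relationship. A rhodium-catalysed anti SN2′ opening of the oxygen bridge by benzoate then shifts the alkene to C2=C3, sets C1 and selects one enantiomer; Mitsunobu inversion at allylic C4 and desilylation finish the route.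

Key step: step 2

Remark: compounds 4 and 5 are racemic and are drawn as the enantiomer that is carried on; the sense in which the ferrocenyl ligand of step 4 selects between the enantiomers is assigned by analogy with ring openings of oxabenzonorbornadiene, and the mirror-image ligand is to be used if the opposite sense is found.

Step 1
Reactants: 1 furan-2-ylmethanol (furfuryl alcohol)
Product: 2 tert-butyl(furan-2-ylmethoxy)dimethylsilane
Conditions: TBSCl (1.1 equiv), imidazole (2 equiv), DMF, 0 °C to rt
Reagents that add atoms: tert-butyldimethylsilyl chloride, CC(C)(C)[Si](C)(C)Cl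
Why: Silylation of a primary alcohol (imidazole-assisted substitution at silicon); the silyl ether should survive the cycloaddition, the ring opening and the Mitsunobu step and can be removed at the end without base.

Step 2
Reactants: 2 tert-butyl(furan-2-ylmethoxy)dimethylsilane; 3 vinylene carbonate (1,3-dioxol-2-one)
Product: 4 exo-4-{[tert-butyl(dimethyl)silyl]oxymethyl}-3a,4,7,7a-tetrahydro-4,7-epoxy-1,3-benzodioxol-2-one (racemic exo adduct, carbonate syn to the oxygen bridge)
Conditions: 3 (1.5 equiv), BHT (1 mol %), neat, sealed tube, 125 °C; exo isomer separated by crystallisation or chromatography, endo isomer returned to the reaction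
Reagents that add atoms: none
Why: Thermal normal-electron-demand Diels–Alder reaction: the furan (C2 and C5 termini) and the Z-alkene of vinylene carbonate combine in a concerted, suprafacial [4+2] process, the closest known case being the cycloaddition of furan itself with vinylene carbonate. The six-membered carbocycle is closed by this cycloaddition, both new C–C bonds forming in the same event (one at the substituted and one at the unsubstituted furan α-carbon), which gives the oxygen-bridged bicycle. The two bridgehead centres are fixed relative to each other by the oxygen bridge, the cis relationship of the two carbonate-bearing carbons is transmitted stereospecifically from the Z-dienophile, and their exo orientation is the one expected to prevail under the reversible, equilibrating conditions. The step needs only exo over endo selectivity, because the symmetrical dienophile removes any regiochemical question; nothing in the substrate enforces exo kinetically, so the endo isomer is separated and recycled by cycloreversion. The product is racemic, and the absolute configuration is selected in step 4.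

Step 3
Reactants: 4 racemic exo carbonate adduct
Product: 5 (1S,2S,3R,4S)-1-{[tert-butyl(dimethyl)silyl]oxymethyl}-7-oxabicyclo[2.2.1]hept-5-ene-2,3-diol (2-exo,3-exo; racemic)
Conditions: K2CO3 (0.2 equiv), MeOH, 0 °C to rt
Reagents that add atoms: none
Why: Base-catalysed transesterification (methanolysis) of the strained five-membered cyclic carbonate; the silyl ether and all stereocentres are untouched.

Step 4
Reactants: 5 racemic exo-diol
Product: 6 (1S,4S,5S,6S)-6-{[tert-butyl(dimethyl)silyl]oxymethyl}-4,5,6-trihydroxycyclohex-2-en-1-yl benzoate
Conditions: [Rh(cod)Cl]2 (2.5 mol %), (S)-1-[(R)-2-(diphenylphosphino)ferrocenyl]ethyldi-tert-butylphosphine (6 mol %), Bu4NI (10 mol %), PhCO2H (0.55 equiv), Et3N (0.6 equiv), THF, 70 °C, stopped at about half conversion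
Reagents that add atoms: benzoic acid, O=C(O)c1ccccc1
Why: Rhodium-catalysed asymmetric ring opening of an oxabicyclic alkene (anti SN2′): the exo-bound monovalent rhodium should insert with retention into the less hindered bridgehead C4–O bond and benzoate should attack the resulting allyl at C6, next to the alkoxide carbon and anti to the metal, so that the new C–O stereocentre is trans to the tertiary hydroxyl, while the ligand should allow only the (1S,2S,3R,4S)-enantiomer, in which the catalyst-preferred C–O bond is the accessible secondary one, to react quickly (kinetic resolution, the mirror-image enantiomer being left behind or diverted to a separable regioisomer).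

Step 5
Reactants: 6 monobenzoate triol
Product: 7 (1S,4R,5S,6S)-6-{[tert-butyl(dimethyl)silyl]oxymethyl}-5,6-dihydroxycyclohex-2-ene-1,4-diyl dibenzoate
Conditions: PPh3 (1.5 equiv), DIAD (1.5 equiv), PhCO2H (1.5 equiv), THF, 0 °C to rt
Reagents that add atoms: benzoic acid, O=C(O)c1ccccc1
Why: Mitsunobu reaction: of the three hydroxyls only the allylic secondary one at C4 should be activated as the oxyphosphonium ion and displaced by benzoate in an SN2 process with inversion, which converts the all-cis triol into the trans C4-benzoate/C5-hydroxyl arrangement, the C5 hydroxyl (next to the quaternary carbon) and the tertiary C6 hydroxyl being too hindered to react.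

Step 6
Reactants: 7 dibenzoate silyl ether
Product: 8 (1S,4R,5S,6S)-5,6-dihydroxy-6-(hydroxymethyl)cyclohex-2-ene-1,4-diyl dibenzoate (CNP0212417.1)
Conditions: HF·pyridine, pyridine, THF, 0 °C to rt
Reagents that add atoms: none
Why: Fluoride-mediated desilylation under mildly acidic conditions, chosen so that neither benzoate should migrate to the liberated primary hydroxyl or to the neighbouring secondary one; no stereocentre is touched.

Compound list
1 | furan-2-ylmethanol (furfuryl alcohol) | OCc1ccco1 | starting material
2 | tert-butyl(furan-2-ylmethoxy)dimethylsilane | CC(C)(C)[Si](C)(C)OCc1ccco1 | intermediate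
3 | vinylene carbonate (1,3-dioxol-2-one) | O=C1OC=CO1 | starting material
4 | exo-4-{[tert-butyl(dimethyl)silyl]oxymethyl}-3a,4,7,7a-tetrahydro-4,7-epoxy-1,3-benzodioxol-2-one, the 2-exo,3-exo cyclic carbonate of diol 5 (racemic, drawn as the enantiomer carried on) | CC(C)(C)[Si](C)(C)OC[C@]12C=C[C@H](O1)[C@@H]3OC(=O)O[C@@H]32 | intermediate
5 | (1S,2S,3R,4S)-1-{[tert-butyl(dimethyl)silyl]oxymethyl}-7-oxabicyclo[2.2.1]hept-5-ene-2,3-diol, both hydroxyls exo (racemic, drawn as the enantiomer carried on) | CC(C)(C)[Si](C)(C)OC[C@]12C=C[C@H](O1)[C@H](O)[C@@H]2O | intermediate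
6 | (1S,4S,5S,6S)-6-{[tert-butyl(dimethyl)silyl]oxymethyl}-4,5,6-trihydroxycyclohex-2-en-1-yl benzoate | O=C(O[C@H]1C=C[C@H](O)[C@H](O)[C@@]1(O)CO[Si](C)(C)C(C)(C)C)c1ccccc1 | intermediate
7 | (1S,4R,5S,6S)-6-{[tert-butyl(dimethyl)silyl]oxymethyl}-5,6-dihydroxycyclohex-2-ene-1,4-diyl dibenzoate | O=C(O[C@H]1C=C[C@@H](OC(=O)c2ccccc2)[C@H](O)[C@@]1(O)CO[Si](C)(C)C(C)(C)C)c1ccccc1 | intermediate
8 | (1S,4R,5S,6S)-5,6-dihydroxy-6-(hydroxymethyl)cyclohex-2-ene-1,4-diyl dibenzoate | O=C(O[C@H]1C=C[C@@H](OC(=O)c2ccccc2)[C@H](O)[C@@]1(O)CO)c1ccccc1 | target

Total step count: 6. Longest linear sequence: 6 steps (1 → 2 → 4 → 5 → 6 → 7 → 8).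

Steps most likely to fail

Step 4. The two enantiomers of 5 may be opened at similar rates, or ionisation of the other bridgehead C–O bond may compete, so that 6 would form with eroded enantiomeric purity or together with a regioisomer. The fallback resolves the material through covalent diastereomers before the ring opening, so that the opening no longer has to tell the enantiomers apart. It sets out from 1, which is acylated with (1S)-camphanic chloride (pyridine, CH2Cl2) to furan-2-ylmethyl (1S)-camphanate F1. Cycloaddition of F1 with 3 under the conditions of step 2, followed by fractional crystallisation of the exo diastereomers, should give the exo carbonate adduct camphanate with the bridgehead configuration of 5, F2. K2CO3 in MeOH then removes carbonate and camphanate to give (1S,2S,3R,4S)-1-(hydroxymethyl)-7-oxabicyclo[2.2.1]hept-5-ene-2,3-diol F3. Selective silylation of the primary hydroxyl (TBSCl, imidazole, CH2Cl2, −20 °C) returns to the route at 5, now as the single (1S,2S,3R,4S) enantiomer, which is opened to 6 with the same matched catalyst and a full equivalent of benzoic acid.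

Step 2. The exo/endo ratio may be unfavourable, and cycloreversion and polymerisation of the dienophile at the required temperature may hold conversion down. The fallback builds the same bicycle with an acetylene equivalent and takes the exo-diol geometry from an osmylation instead of from the cycloaddition; the same two ring bonds are still formed in the cycloaddition. It sets out from 2, which reacts with (Z)-1,2-bis(phenylsulfonyl)ethene (CH2Cl2, rt to 40 °C) to give 1-{[tert-butyl(dimethyl)silyl]oxymethyl}-2,3-bis(phenylsulfonyl)-7-oxabicyclo[2.2.1]hept-5-ene F4 (racemic; the sulfonyl configuration is of no consequence). Reductive elimination with Na(Hg) (NaH2PO4, MeOH/THF, −20 °C) gives the achiral 1-{[tert-butyl(dimethyl)silyl]oxymethyl}-7-oxabicyclo[2.2.1]hepta-2,5-diene F5. Dihydroxylation of one of its two equivalent alkenes from the exo face (OsO4 cat., NMO 1 equiv, acetone/H2O, 0 °C) comes back to the route at racemic 5.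

Step 5. Benzoate may attack in the SN2′ sense (allylic transposition), elimination may occur, or the wrong hydroxyl may be activated through a cyclic phosphorane of a cis-diol. The fallback inverts C4 by oxidation and directed reduction and then acylates, instead of displacing. It sets out from 6: chemoselective oxidation of the allylic alcohol with MnO2 (CH2Cl2, rt) gives (1S,5R,6S)-6-{[tert-butyl(dimethyl)silyl]oxymethyl}-5,6-dihydroxy-4-oxocyclohex-2-en-1-yl benzoate F6. Reduction with Me4NBH(OAc)3 (MeCN/AcOH, −20 °C), with hydride delivered from the face of the neighbouring C5 hydroxyl, should give the trans-diol (1S,4R,5S,6S)-6-{[tert-butyl(dimethyl)silyl]oxymethyl}-4,5,6-trihydroxycyclohex-2-en-1-yl benzoate F7. Selective benzoylation of its unhindered allylic hydroxyl (BzCl 1.05 equiv, 2,4,6-collidine, CH2Cl2, −40 °C) comes back to the route at 7.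

Further compounds
F1 | step 4 | furan-2-ylmethyl (1S,4R)-4,7,7-trimethyl-3-oxo-2-oxabicyclo[2.2.1]heptane-1-carboxylate (furfuryl (1S)-camphanate) | C[C@]12CC[C@](C(=O)OCc3ccco3)(OC1=O)C2(C)C
F2 | step 4 | (1S)-camphanate ester of the exo carbonate adduct, bicyclic part configured as in 4 and 5 (single diastereomer) | C[C@]12CC[C@](C(=O)OC[C@]34C=C[C@H](O3)[C@@H]3OC(=O)O[C@@H]34)(OC1=O)C2(C)C
F3 | step 4 | (1S,2S,3R,4S)-1-(hydroxymethyl)-7-oxabicyclo[2.2.1]hept-5-ene-2,3-diol (both ring hydroxyls exo) | OC[C@]12C=C[C@H](O1)[C@H](O)[C@@H]2O
F4 | step 2 | 1-{[tert-butyl(dimethyl)silyl]oxymethyl}-2,3-bis(phenylsulfonyl)-7-oxabicyclo[2.2.1]hept-5-ene (racemic, drawn as the cis,exo isomer) | CC(C)(C)[Si](C)(C)OC[C@]12C=C[C@H](O1)[C@H](S(=O)(=O)c1ccccc1)[C@@H]2S(=O)(=O)c1ccccc1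
F5 | step 2 | 1-{[tert-butyl(dimethyl)silyl]oxymethyl}-7-oxabicyclo[2.2.1]hepta-2,5-diene (achiral) | CC(C)(C)[Si](C)(C)OCC12C=CC(O1)C=C2
F6 | step 5 | (1S,5R,6S)-6-{[tert-butyl(dimethyl)silyl]oxymethyl}-5,6-dihydroxy-4-oxocyclohex-2-en-1-yl benzoate | O=C(O[C@H]1C=CC(=O)[C@H](O)[C@@]1(O)CO[Si](C)(C)C(C)(C)C)c1ccccc1
F7 | step 5 | (1S,4R,5S,6S)-6-{[tert-butyl(dimethyl)silyl]oxymethyl}-4,5,6-trihydroxycyclohex-2-en-1-yl benzoate | O=C(O[C@H]1C=C[C@@H](O)[C@H](O)[C@@]1(O)CO[Si](C)(C)C(C)(C)C)c1ccccc1
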